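## Retrosynthetic overview
1. The enal comes from late allylic oxidation (CH3 to CHO) of the isopropenyl bis-isovalerate, so no stereocentre is touched at the end.
2. The dihydrofuran is the only ring to be built. The O1–C2 bond forms when a phenoxide opens a trans aryl vinyl epoxide with inversion. This is coupled to transfer of the aryl-bound isovaleryl group onto the C3 oxygen (new catalytic isomerisation).
3. The vinyl epoxide comes from dehydration of an epoxy tertiary alcohol, made by Shi epoxidation of an (E)-allylic alcohol. The second alkene stays masked as the carbinol, so only one C=C meets the oxidant.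
4. The (E)-alkene comes from a Heck reaction of an aryl bromide with 2-methylbut-3-en-2-ol. Both isovalerates go on in one acylation, and C1' is set by transfer hydrogenation of 3'-bromo-4'-hydroxyacetophenone.

Assumption: the SMILES is read as 2R,3S (2,3-trans) and 1'R. The L-fructose-derived Shi ketone and n-Bu4N(OPh) are bought and are not counted as steps.

## Route

**Step 1**
Reactants: 1 1-(3-bromo-4-hydroxyphenyl)ethan-1-one
Product: 2 2-bromo-4-[(1R)-1-hydroxyethyl]phenol
Conditions: RuCl[(R,R)-TsDPEN](p-cymene) (0.5 mol %), HCO2H–Et3N (5:2), 28 °C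
Reagents that add atoms: none
Why: Noyori–Ikariya asymmetric transfer hydrogenation, in which the (R,R)-catalyst gives the (R)-1-arylethanol from aryl methyl ketones (typically 95% ee or better), leaves C–Br and the phenol alone, and benefits from the ortho bromine damping quinone-methide ionisation of the product.

**Step 2**
Reactants: 2 2-bromo-4-[(1R)-1-hydroxyethyl]phenol; 3 3-methylbutanoic anhydride (2.4 equiv)
Product: 4 (1R)-1-[3-bromo-4-(3-methylbutanoyloxy)phenyl]ethyl 3-methylbutanoate
Conditions: 4-(dimethylamino)pyridine (5 mol %), Et3N, CH2Cl2, 0 °C to rt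
Reagents that add atoms: 3-methylbutanoic anhydride, CC(C)CC(=O)OC(=O)CC(C)C
Why: DMAP-catalysed acylation esterifies both hydroxyls in one operation without breaking the C1'–O bond (retention), and the anhydride avoids HCl, which could ionise the p-hydroxybenzylic alcohol.

**Step 3**
Reactants: 4 (1R)-1-[3-bromo-4-(3-methylbutanoyloxy)phenyl]ethyl 3-methylbutanoate; 5 2-methylbut-3-en-2-ol
Product: 6 (1R)-1-{3-[(1E)-3-hydroxy-3-methylbut-1-en-1-yl]-4-(3-methylbutanoyloxy)phenyl}ethyl 3-methylbutanoate
Conditions: Pd(OAc)2 (2 mol %), P(o-tol)3 (6 mol %), Et3N, MeCN, 85 °C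
Reagents that add atoms: 2-methylbut-3-en-2-ol, C=CC(C)(C)O
Why: Mizoroki–Heck reaction, in which syn-carbopalladation at the terminal carbon and syn β-hydride elimination give only the E-alkene, the fully substituted carbinol carbon blocks chain-walking, and both esters tolerate the amine base.

**Step 4**
Reactants: 6 (1R)-1-{3-[(1E)-3-hydroxy-3-methylbut-1-en-1-yl]-4-(3-methylbutanoyloxy)phenyl}ethyl 3-methylbutanoate
Product: 7 (1R)-1-{3-[(2S,3R)-3-(2-hydroxypropan-2-yl)oxiran-2-yl]-4-(3-methylbutanoyloxy)phenyl}ethyl 3-methylbutanoate (trans-epoxide, benzylic carbon S)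
Conditions: 1,2:4,5-di-O-isopropylidene-β-L-erythro-2,3-hexodiulo-2,6-pyranose (L-fructose-derived Shi ketone, 30 mol %), 2KHSO5·KHSO4·K2SO4 (Oxone), K2CO3, n-Bu4NHSO4, MeCN–CH2(OMe)2 / aq. Na2B4O7–Na2H2(EDTA) buffer, −5 to 0 °C, 2 h
Reagents that add atoms: potassium peroxymonosulfate KHSO5, [K+].[O-]S(=O)(=O)OO
Why: Shi epoxidation, in which the chiral dioxirane attacks the only C=C through the spiro transition state, the L-series ketone gives the (S)-benzylic trans-epoxide (the D-series gives R,R with trans-β-methylstyrene), and low temperature with a short run limits hydrolysis of the aryl ester.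

**Step 5**
Reactants: 7 (1R)-1-{3-[(2S,3R)-3-(2-hydroxypropan-2-yl)oxiran-2-yl]-4-(3-methylbutanoyloxy)phenyl}ethyl 3-methylbutanoate
Product: 8 (1R)-1-{4-(3-methylbutanoyloxy)-3-[(2S,3S)-3-(prop-1-en-2-yl)oxiran-2-yl]phenyl}ethyl 3-methylbutanoate
Conditions: Ph2S[OC(CF3)2Ph]2 (Martin sulfurane, 1.3 equiv), CH2Cl2, −20 °C to rt; cold aq. K2CO3 wash; short Et3N-deactivated silica plug
Reagents that add atoms: none
Why: Martin sulfurane dehydration of a tertiary alcohol through the alkoxysulfonium ion, where only the methyl β-hydrogens can leave (loss of the epoxide C–H would give a methyleneoxirane), epoxides are inert to the reagent, and both epoxide carbons keep their geometry (the descriptor changes from R to S only through priorities).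

**Step 6**
Reactants: 8 (1R)-1-{4-(3-methylbutanoyloxy)-3-[(2S,3S)-3-(prop-1-en-2-yl)oxiran-2-yl]phenyl}ethyl 3-methylbutanoate
Product: 9 (1R)-1-[(2R,3S)-3-(3-methylbutanoyloxy)-2-(prop-1-en-2-yl)-2,3-dihydro-1-benzofuran-5-yl]ethyl 3-methylbutanoate
Conditions: n-Bu4N(OPh) (5 mol %), THF (0.2 M), 4 Å molecular sieves, 40 °C
Reagents that add atoms: none
Why: Proposed new method: a phenoxide-catalysed acyl-transfer cycloisomerisation, in which PhO− takes the aryl-bound isovaleryl group by degenerate transesterification and frees the substrate phenoxide; this phenoxide attacks the allylically activated epoxide carbon from the rear (attack at the benzylic carbon would need a four-membered ring) and forms O1–C2 with inversion (S to R) while the C3–O bond is untouched (3S, hence 2,3-trans); the released C3 alkoxide is far more basic than a phenoxide and strips the isovaleryl group from the aryl ester of the next molecule or from PhOC(O)CH2CHMe2, so the chain runs on 5 mol % catalyst, no reagent is consumed and the former phenol protecting group ends as the C3 ester; the closest known reaction types are the onium-salt-catalysed intermolecular addition of aryl esters across epoxides and the base-induced cyclisation of 2-(oxiran-2-yl)phenols to 2,3-dihydrobenzofuran-3-ols, neither of which has been shown as an intramolecular ester-to-ester relay, on a vinyl epoxide, or stereospecifically.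

**Step 7**
Reactants: 9 (1R)-1-[(2R,3S)-3-(3-methylbutanoyloxy)-2-(prop-1-en-2-yl)-2,3-dihydro-1-benzofuran-5-yl]ethyl 3-methylbutanoate
Product: 11 (1R)-1-[(2R,3S)-3-(3-methylbutanoyloxy)-2-(3-oxoprop-1-en-2-yl)-2,3-dihydro-1-benzofuran-5-yl]ethyl 3-methylbutanoate (target), via allylic alcohol 10 (not isolated)
Conditions: SeO2 (0.5 equiv), t-BuOOH (5.5 M in decane, 3 equiv), CH2Cl2, 0 °C to rt; aqueous wash; then Dess–Martin periodinane (1.2 equiv), CH2Cl2, 0 °C
Reagents that add atoms: selenium dioxide SeO2, O=[Se]=O; tert-butyl hydroperoxide, CC(C)(C)OO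
Why: Riley-type allylic oxidation under Sharpless–Umbreit conditions (ene reaction, then [2,3]-sigmatropic shift) takes the methyl group of the 1,1-disubstituted alkene rather than the tertiary, oxygen-deactivated C2–H, Dess–Martin oxidation converts the alcohol/enal mixture fully to the enal, no stereocentre is touched, and the trans ester has no anti-periplanar C2–H, which slows loss of isovaleric acid to the benzofuran under these mild conditions.

## Compound list
1 | 1-(3-bromo-4-hydroxyphenyl)ethan-1-one | CC(=O)c1ccc(O)c(Br)c1 | starting material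
2 | 2-bromo-4-[(1R)-1-hydroxyethyl]phenol | Oc1ccc([C@@H](C)O)cc1Br | intermediate
3 | 3-methylbutanoic (isovaleric) anhydride | CC(C)CC(=O)OC(=O)CC(C)C | starting material
4 | (1R)-1-[3-bromo-4-(3-methylbutanoyloxy)phenyl]ethyl 3-methylbutanoate | CC(C)CC(=O)Oc1ccc([C@@H](C)OC(=O)CC(C)C)cc1Br | intermediate
5 | 2-methylbut-3-en-2-ol | C=CC(C)(C)O | starting material
6 | (1R)-1-{3-[(1E)-3-hydroxy-3-methylbut-1-en-1-yl]-4-(3-methylbutanoyloxy)phenyl}ethyl 3-methylbutanoate | CC(C)(O)/C=C/c1cc([C@@H](C)OC(=O)CC(C)C)ccc1OC(=O)CC(C)C | intermediate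
7 | (1R)-1-{3-[(2S,3R)-3-(2-hydroxypropan-2-yl)oxiran-2-yl]-4-(3-methylbutanoyloxy)phenyl}ethyl 3-methylbutanoate | CC(C)(O)[C@@H]1O[C@H]1c1cc([C@@H](C)OC(=O)CC(C)C)ccc1OC(=O)CC(C)C | intermediate
8 | (1R)-1-{4-(3-methylbutanoyloxy)-3-[(2S,3S)-3-(prop-1-en-2-yl)oxiran-2-yl]phenyl}ethyl 3-methylbutanoate | C=C(C)[C@@H]1O[C@H]1c1cc([C@@H](C)OC(=O)CC(C)C)ccc1OC(=O)CC(C)C | intermediate
9 | (1R)-1-[(2R,3S)-3-(3-methylbutanoyloxy)-2-(prop-1-en-2-yl)-2,3-dihydro-1-benzofuran-5-yl]ethyl 3-methylbutanoate | C=C(C)[C@H]1Oc2ccc([C@@H](C)OC(=O)CC(C)C)cc2[C@@H]1OC(=O)CC(C)C | intermediate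
10 | (1R)-1-[(2R,3S)-2-(3-hydroxyprop-1-en-2-yl)-3-(3-methylbutanoyloxy)-2,3-dihydro-1-benzofuran-5-yl]ethyl 3-methylbutanoate (not isolated) | C=C(CO)[C@H]1Oc2ccc([C@@H](C)OC(=O)CC(C)C)cc2[C@@H]1OC(=O)CC(C)C | intermediate
11 | (1R)-1-[(2R,3S)-3-(3-methylbutanoyloxy)-2-(3-oxoprop-1-en-2-yl)-2,3-dihydro-1-benzofuran-5-yl]ethyl 3-methylbutanoate | C=C(C=O)[C@H]1Oc2ccc([C@@H](C)OC(=O)CC(C)C)cc2[C@@H]1OC(=O)CC(C)C | target

## Step count and risks
Total steps: 7. Longest linear sequence: 7.

**Step 6 (the proposed new step).**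
- The ring closure has to open an epoxide carbon that lies inside the forming five-membered ring, so it may be slow.
- The phenoxide could instead push the benzylic C–O bond open (quinone methide, then ketone or benzofuran).
- It could attack the alkene terminus to give a seven-membered ether, or react between molecules.
- Fallback with known chemistry, setting out from 8: K2CO3 in MeOH at 0 °C methanolyses the aryl ester selectively. The phenoxide closes onto the epoxide in the established base-induced manner to give (1R)-1-[(2R,3S)-3-hydroxy-2-(prop-1-en-2-yl)-2,3-dihydro-1-benzofuran-5-yl]ethyl 3-methylbutanoate F1. This alcohol is esterified with 3, DMAP and Et3N in CH2Cl2, and the route is rejoined at 9 (one step more).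

**Step 5.**
- The alkoxysulfonium ion sits next to an acid-labile aryl epoxide, so ionisation with rearrangement is possible.
- The doubly activated epoxide 8 may not survive handling.
- Fallback, setting out from 7: close the ring first and make the alkene afterwards. K2CO3/MeOH at 0 °C cleaves the aryl ester. The base is kept weak so that the tertiary alkoxide and a Payne shift stay out. The phenoxide opens the epoxide to the diol (1R)-1-[(2S,3S)-3-hydroxy-2-(2-hydroxypropan-2-yl)-2,3-dihydro-1-benzofuran-5-yl]ethyl 3-methylbutanoate F2.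
- Reagent 3 with DMAP then acylates only the secondary hydroxyl, giving (1R)-1-[(2S,3S)-2-(2-hydroxypropan-2-yl)-3-(3-methylbutanoyloxy)-2,3-dihydro-1-benzofuran-5-yl]ethyl 3-methylbutanoate F3.
- Burgess reagent (MeO2CN−SO2N+Et3, toluene, 50 °C) dehydrates the tertiary alcohol. This is the classical way to make the isopropenyl group of tremetone- and rotenone-type dihydrobenzofurans. The route is rejoined at 9.

**Step 7.**
- Conversion may be low on the electron-poor 1,1-disubstituted alkene.
- The ene reaction may take the C2–H instead of the methyl group.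
- Acid-promoted loss of isovaleric acid would give the benzofuran.
- Fallback, setting out from 9: replace the selenium chemistry by halogenation and amine-oxide oxidation. Ene-type chlorination with Ca(OCl)2 and solid CO2 in CH2Cl2–H2O at 0 °C gives (1R)-1-[(2R,3S)-2-(3-chloroprop-1-en-2-yl)-3-(3-methylbutanoyloxy)-2,3-dihydro-1-benzofuran-5-yl]ethyl 3-methylbutanoate F4. N-Methylmorpholine N-oxide in MeCN at rt to 40 °C (Ganem-type oxidation of an allylic chloride) then delivers the enal, and the route is rejoined at 11.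

## Further compounds
F1 | step 6 | (1R)-1-[(2R,3S)-3-hydroxy-2-(prop-1-en-2-yl)-2,3-dihydro-1-benzofuran-5-yl]ethyl 3-methylbutanoate | C=C(C)[C@H]1Oc2ccc([C@@H](C)OC(=O)CC(C)C)cc2[C@@H]1O
F2 | step 5 | (1R)-1-[(2S,3S)-3-hydroxy-2-(2-hydroxypropan-2-yl)-2,3-dihydro-1-benzofuran-5-yl]ethyl 3-methylbutanoate | CC(C)(O)[C@H]1Oc2ccc([C@@H](C)OC(=O)CC(C)C)cc2[C@@H]1O
F3 | step 5 | (1R)-1-[(2S,3S)-2-(2-hydroxypropan-2-yl)-3-(3-methylbutanoyloxy)-2,3-dihydro-1-benzofuran-5-yl]ethyl 3-methylbutanoate | CC(C)(O)[C@H]1Oc2ccc([C@@H](C)OC(=O)CC(C)C)cc2[C@@H]1OC(=O)CC(C)C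
F4 | step 7 | (1R)-1-[(2R,3S)-2-(3-chloroprop-1-en-2-yl)-3-(3-methylbutanoyloxy)-2,3-dihydro-1-benzofuran-5-yl]ethyl 3-methylbutanoate | C=C(CCl)[C@H]1Oc2ccc([C@@H](C)OC(=O)CC(C)C)cc2[C@@H]1OC(=O)CC(C)C
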